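**Retrosynthetic overview**

- Units: A is the 4-hydroxyphenyl flavan (epiafzelechin), B the top epicatechin (its C4 on C6 of A), C the epicatechin whose C8 carries C4 of A, D the bottom epicatechin whose C6 carries C4 of C.
- Feature: the B–A junction is C4(B)–C6(A), and C6 of A is the one ring carbon flanked by O5 and O7. With O5 as the only free phenol, the future C4 of B is brought in as an aldehyde carbon ortho to O5 and closed onto C4a of B's own symmetric 5,7-dioxygenated benzo ring, so the pyran ring of B is made last; hydrogenolysis then gives the target.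
- The A–C–D phenol comes from an A electrophile (C4 acetate) and a C nucleophile (C4(A)–C8(C), hard Lewis acid), then a silver-activated C4 thioether on C forms C4(C)–C6(D) with a D unit whose C8 is blocked by bromine; C and D derive from (−)-epicatechin.
- Unit A and the aldehyde for B both start from glycolate syn-aldol adducts (C2 and C3) that are O-arylated at the benzylic hydroxyl; for A the pyran ring closes by Friedel–Crafts acylation, and the C4 ketone allows O5 alone to be freed.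
- Ring order: pyran ring of A (step 8), rings of C and D from the chiral pool, pyran ring of B (step 26).

Key step: step 26

Assumption: the two N-(benzyloxyacetyl) Evans imides (the phenylalanine-derived 1 for the unit A series, the valine-derived 26 for the unit B series, both inducing in the same sense) and 1,3-bis(benzyloxy)-5-iodobenzene are taken as catalogue compounds, and the C4 epimer ratio of the unit A diol and diacetate is left open because C4 is ionised in the coupling.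

**Route**

Step 1
Reactants: 1 (S)-4-benzyl-3-[(benzyloxy)acetyl]-1,3-oxazolidin-2-one; 2 4-(benzyloxy)benzaldehyde
Product: 4 (4S)-4-benzyl-3-[(2S,3R)-2-(benzyloxy)-3-[4-(benzyloxy)phenyl]-3-hydroxypropanoyl]-1,3-oxazolidin-2-one, via dibutylboron Z-enolate 3 (not isolated)
Conditions: Bu2BOTf, Et3N, CH2Cl2, −78 → 0 °C; 2, −78 → 0 °C; then pH 7 buffer, MeOH, H2O2
Reagents that add atoms: none
Why: Evans syn-aldol reaction of the Z-boron enolate through a closed chair transition state, with the benzyl group of the auxiliary shielding one enolate face, should set the benzylic carbinol (future C2 of unit A, R) and the benzyloxy carbon (future C3) syn to each other in one operation.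

Step 2
Reactants: 4 aldol adduct
Product: 5 (1R,2R)-2-(benzyloxy)-1-[4-(benzyloxy)phenyl]propane-1,3-diol
Conditions: LiBH4, MeOH (1 equiv), THF, 0 °C
Reagents that add atoms: none
Why: Reductive cleavage of the N-acyl oxazolidinone by borohydride should release the primary alcohol and the recoverable auxiliary without touching either stereocentre.

Step 3
Reactants: 5 diol
Product: 6 (1R,2R)-2-(benzyloxy)-1-[4-(benzyloxy)phenyl]-3-[(triisopropylsilyl)oxy]propan-1-ol
Conditions: TIPSCl, imidazole, DMAP (cat.), CH2Cl2, 0 °C → rt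
Reagents that add atoms: chlorotri(propan-2-yl)silane, CC(C)[Si](Cl)(C(C)C)C(C)C
Why: Silylation with a bulky chlorosilane is selective for the primary hydroxyl, which leaves the benzylic hydroxyl as the only nucleophile for the etherification.

Step 4
Reactants: 6 silyl ether; 7 1,3-bis(benzyloxy)-5-iodobenzene
Product: 8 [(2R,3R)-2-(benzyloxy)-3-[3,5-bis(benzyloxy)phenoxy]-3-[4-(benzyloxy)phenyl]propoxy]tri(propan-2-yl)silane
Conditions: CuI (10 mol%), 3,4,7,8-tetramethyl-1,10-phenanthroline (20 mol%), Cs2CO3, 7 (1.5 equiv), toluene, 110 °C, argon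
Reagents that add atoms: none
Why: Copper-catalysed Ullmann-type O-arylation of a secondary alcohol by an aryl iodide makes the bond between oxygen and the arene, so the benzylic stereocentre is carried over with retention.

Step 5
Reactants: 8 aryl ether
Product: 9 (2R,3R)-2-(benzyloxy)-3-[3,5-bis(benzyloxy)phenoxy]-3-[4-(benzyloxy)phenyl]propan-1-ol
Conditions: Bu4NF, THF, 0 °C → rt
Reagents that add atoms: none
Why: Fluoride-induced desilylation should free the primary alcohol under non-acidic conditions that spare the acid-sensitive benzylic aryl ether.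

Step 6
Reactants: 9 primary alcohol
Product: 10 (2S,3R)-2-(benzyloxy)-3-[3,5-bis(benzyloxy)phenoxy]-3-[4-(benzyloxy)phenyl]propanal
Conditions: Dess–Martin periodinane, NaHCO3, CH2Cl2, 0 °C → rt; used crude
Reagents that add atoms: none
Why: Dess–Martin oxidation under buffered, base-free conditions should give the α-alkoxy aldehyde without epimerisation or β-elimination of the aryloxide.

Step 7
Reactants: 10 aldehyde
Product: 11 (2S,3R)-2-(benzyloxy)-3-[3,5-bis(benzyloxy)phenoxy]-3-[4-(benzyloxy)phenyl]propanoic acid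
Conditions: NaClO2, NaH2PO4, 2-methyl-2-butene, t-BuOH/H2O, 0 °C → rt
Reagents that add atoms: sodium chlorite, [Na+].[O-]Cl=O
Why: Pinnick oxidation converts the aldehyde to the acid at about pH 4 while the alkene scavenges hypochlorous acid, which protects the electron-rich rings and the α-stereocentre.

Step 8
Reactants: 11 acid
Product: 13 (2R,3S)-3,5,7-tris(benzyloxy)-2-[4-(benzyloxy)phenyl]-2,3-dihydro-4H-chromen-4-one (2,3-cis), via mixed trifluoroacetic anhydride 12 (not isolated)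
Conditions: (CF3CO)2O (1.2 equiv), CH2Cl2, 0 °C
Reagents that add atoms: none
Why: Intramolecular Friedel–Crafts acylation through the mixed anhydride closes the six-membered ketone ring onto the phloroglucinol-type ring ortho to the ether oxygen (both ortho carbons are equivalent), and the base-free medium should leave the cis-related C2 and C3 centres untouched.

Step 9
Reactants: 13 cis-flavanone
Product: 14 (2R,3S)-3,7-bis(benzyloxy)-2-[4-(benzyloxy)phenyl]-5-hydroxy-2,3-dihydro-4H-chromen-4-one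
Conditions: BCl3 (1.1 equiv), CH2Cl2, −78 °C; aq. NaHCO3
Reagents that add atoms: none
Why: Chelation-controlled Lewis-acid debenzylation, in which boron held between the C4 carbonyl and O5 cleaves only the peri benzyl ether, should distinguish O5 from O7 and from the other benzyl ethers.

Step 10
Reactants: 14 5-hydroxyflavanone
Product: 15 (2R,3R)-3,7-bis(benzyloxy)-2-[4-(benzyloxy)phenyl]chromane-4,5-diol (C4 epimers)
Conditions: LiAlH4, THF, −78 → 0 °C; used at once
Reagents that add atoms: none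
Why: Hydride reduction of the ketone at low temperature gives the benzylic alcohol that becomes the C4 leaving group, and the configuration of the new C4 centre is not controlled and need not be, since C4 is ionised in step 17.

Step 11
Reactants: 15 diol
Product: 16 (2R)-2,3-cis-3,7-bis(benzyloxy)-2-[4-(benzyloxy)phenyl]chromane-4,5-diyl diacetate (C4 epimers)
Conditions: Ac2O, pyridine, DMAP (cat.), CH2Cl2, 0 °C
Reagents that add atoms: acetic anhydride, CC(=O)OC(C)=O
Why: Acetylation turns the 4-hydroxyl into the leaving group and masks O5 as an aryl acetate, which also lowers the nucleophilicity of this ring toward self-condensation.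

Step 12
Reactants: 17 (−)-epicatechin
Product: 18 5,7,3′,4′-tetra-O-benzyl-(−)-epicatechin
Conditions: BnBr, K2CO3, DMF, 0 °C → rt
Reagents that add atoms: benzyl bromide, BrCc1ccccc1
Why: Williamson etherification with carbonate as base alkylates the four phenols and leaves the secondary alcohol and both stereocentres alone.

Step 13
Reactants: 18 tetra-O-benzyl epicatechin
Product: 19 (2R,3R)-3,5,7-tris(benzyloxy)-2-[3,4-bis(benzyloxy)phenyl]chromane
Conditions: NaH, BnBr, DMF, 0 °C → rt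
Reagents that add atoms: benzyl bromide, BrCc1ccccc1
Why: Williamson etherification of the sodium alkoxide benzylates O3.

Step 14
Reactants: 19 penta-O-benzyl epicatechin
Product: 20 (2R,3R,4S)-3,5,7-tris(benzyloxy)-2-[3,4-bis(benzyloxy)phenyl]-4-(2-ethoxyethoxy)chromane (4β)
Conditions: DDQ, 2-ethoxyethanol, CH2Cl2, rt
Reagents that add atoms: 2-ethoxyethanol, CCOCCO
Why: DDQ benzylic oxidation removes hydride from C4, and the alcohol adds to the oxygen-stabilised cation on the face anti to the 3-benzyloxy group, which sets C4 as the 4β ether.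

Step 15
Reactants: 20 4β-ether
Product: 21 (2R,3S,4S)-3,5,7-tris(benzyloxy)-2-[3,4-bis(benzyloxy)phenyl]-4-[(2,6-dimethylphenyl)sulfanyl]chromane (4β)
Conditions: 2,6-dimethylbenzenethiol, BF3·OEt2 (0.5 equiv), CH2Cl2, −78 → −40 °C
Reagents that add atoms: 2,6-dimethylbenzenethiol, Cc1cccc(C)c1S
Why: Lewis-acid-promoted SN1 exchange at C4, with the thiol adding anti to the 3-benzyloxy group, installs a 4β thioether that hard Lewis acids do not ionise.

Step 16
Reactants: 19 penta-O-benzyl epicatechin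
Product: 22 (2R,3R)-3,5,7-tris(benzyloxy)-2-[3,4-bis(benzyloxy)phenyl]-8-bromochromane
Conditions: NBS, CH2Cl2, −40 → 0 °C
Reagents that add atoms: N-bromosuccinimide, O=C1CCC(=O)N1Br
Why: Electrophilic aromatic bromination of the 5,7-dibenzyloxy ring goes to C8, the less hindered activated position, which leaves C6 as the only nucleophilic carbon of unit D.

Step 17
Reactants: 16 unit A diacetate; 21 unit C thioether (2 equiv, excess recovered)
Product: 23 5-O-acetyl-3,7,4′-tri-O-benzylepiafzelechin-(4β→8)-[3,5,7,3′,4′-penta-O-benzyl-4β-(2,6-dimethylphenylthio)epicatechin]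
Conditions: BF3·OEt2, CH2Cl2, −78 → −20 °C
Reagents that add atoms: none
Why: Lewis-acid-promoted Friedel–Crafts flavan coupling: ionisation of the C4 acetate gives a cation that C8 of 21 (the usual, less hindered site) attacks anti to the 3-benzyloxy group, which sets C4 of unit A as 4β while the thioether is untouched by the hard acid.

Step 18
Reactants: 23 dimer thioether; 22 8-bromo unit D (3 equiv, excess recovered)
Product: 24 5-O-acetyl-3,7,4′-tri-O-benzylepiafzelechin-(4β→8)-(3,5,7,3′,4′-penta-O-benzylepicatechin)-(4β→6)-(8-bromo-3,5,7,3′,4′-penta-O-benzylepicatechin)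
Conditions: AgBF4, 2,6-di-tert-butyl-4-methylpyridine, 4 Å MS, THF/CH2Cl2, −20 °C → rt, dark
Reagents that add atoms: none
Why: Thiophilic activation of the C4 thioether by monovalent silver, buffered by the hindered pyridine, gives the C4 cation of unit C in a Friedel–Crafts flavan coupling, and C6 of 22 (C8 being blocked by bromine) attacks anti to the 3-benzyloxy group to set C4 of unit C as 4β.

Step 19
Reactants: 24 trimer acetate
Product: 25 3,7,4′-tri-O-benzylepiafzelechin-(4β→8)-(3,5,7,3′,4′-penta-O-benzylepicatechin)-(4β→6)-(8-bromo-3,5,7,3′,4′-penta-O-benzylepicatechin) with free 5-hydroxyl on unit A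
Conditions: K2CO3 (0.5 equiv), MeOH/THF, rt
Reagents that add atoms: none
Why: Base-catalysed methanolysis (transesterification) of the aryl acetate frees O5 of unit A as the only phenol of the molecule.

Step 20
Reactants: 26 (4S)-3-[(benzyloxy)acetyl]-4-(propan-2-yl)-1,3-oxazolidin-2-one; 27 3,4-bis(benzyloxy)benzaldehyde
Product: 29 (4S)-3-[(2S,3R)-2-(benzyloxy)-3-[3,4-bis(benzyloxy)phenyl]-3-hydroxypropanoyl]-4-(propan-2-yl)-1,3-oxazolidin-2-one, via dibutylboron Z-enolate 28 (not isolated)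
Conditions: Bu2BOTf, Et3N, CH2Cl2, −78 → 0 °C; 27, −78 → 0 °C; then pH 7 buffer, MeOH, H2O2
Reagents that add atoms: none
Why: Evans syn-aldol reaction of the valine-derived glycolate imide through the Z-boron enolate and a closed chair transition state, in which the isopropyl group shields the same enolate face as the benzyl group of 1 does in step 1, should set the future C2 (R) and C3 of unit B syn in the same absolute sense.

Step 21
Reactants: 29 aldol adduct
Product: 30 (1R,2R)-2-(benzyloxy)-1-[3,4-bis(benzyloxy)phenyl]propane-1,3-diol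
Conditions: LiBH4, MeOH (1 equiv), THF, 0 °C
Reagents that add atoms: none
Why: Reductive cleavage of the N-acyl oxazolidinone by borohydride gives the diol with both stereocentres intact and releases the recoverable auxiliary.

Step 22
Reactants: 30 diol
Product: 31 (1R,2R)-2-(benzyloxy)-1-[3,4-bis(benzyloxy)phenyl]-3-[(triisopropylsilyl)oxy]propan-1-ol
Conditions: TIPSCl, imidazole, DMAP (cat.), CH2Cl2, 0 °C → rt
Reagents that add atoms: chlorotri(propan-2-yl)silane, CC(C)[Si](Cl)(C(C)C)C(C)C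
Why: Selective silylation of the primary hydroxyl with a bulky chlorosilane leaves the benzylic hydroxyl free.

Step 23
Reactants: 31 silyl ether; 7 1,3-bis(benzyloxy)-5-iodobenzene
Product: 32 [(2R,3R)-2-(benzyloxy)-3-[3,4-bis(benzyloxy)phenyl]-3-[3,5-bis(benzyloxy)phenoxy]propoxy]tri(propan-2-yl)silane
Conditions: CuI (10 mol%), 3,4,7,8-tetramethyl-1,10-phenanthroline (20 mol%), Cs2CO3, 7 (1.5 equiv), toluene, 110 °C, argon
Reagents that add atoms: none
Why: Copper-catalysed Ullmann-type O-arylation forms the aryl ether at oxygen with retention at the benzylic carbon, which fixes the future C2–O1 bond of unit B.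

Step 24
Reactants: 32 aryl ether
Product: 33 (2R,3R)-2-(benzyloxy)-3-[3,4-bis(benzyloxy)phenyl]-3-[3,5-bis(benzyloxy)phenoxy]propan-1-ol
Conditions: Bu4NF, THF, 0 °C → rt
Reagents that add atoms: none
Why: Fluoride-induced desilylation frees the primary alcohol without acid.

Step 25
Reactants: 33 primary alcohol
Product: 34 (2S,3R)-2-(benzyloxy)-3-[3,4-bis(benzyloxy)phenyl]-3-[3,5-bis(benzyloxy)phenoxy]propanal
Conditions: Dess–Martin periodinane, NaHCO3, CH2Cl2, 0 °C → rt; used crude at once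
Reagents that add atoms: none
Why: Dess–Martin oxidation under buffered, base-free conditions should deliver the configurationally labile α-alkoxy aldehyde without epimerisation.

Step 26
Reactants: 25 trimer phenol; 34 aldehyde (1.5 equiv)
Product: 38 (3,5,7,3′,4′-penta-O-benzylepicatechin)-(4β→6)-(3,7,4′-tri-O-benzylepiafzelechin)-(4β→8)-(3,5,7,3′,4′-penta-O-benzylepicatechin)-(4β→6)-(8-bromo-3,5,7,3′,4′-penta-O-benzylepicatechin) with free 5-hydroxyl on unit A, via magnesium phenoxide 35 (not isolated), via carbinol adduct 36 (not isolated), via ortho-quinone methide 37 (not isolated)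
Conditions: EtMgBr (1.0 equiv), Et2O, 0 °C; solvent changed to CH2Cl2; 34, rt; then BF3·OEt2, −78 → −20 °C
Reagents that add atoms: none
Why: Proposed new method: EtMgBr turns the only acidic group of 25 into bromomagnesium phenoxide 35, which binds the aldehyde of 34 at magnesium and delivers it through a six-membered chelate to C6, the sole unsubstituted carbon ortho to O5 (C4a is quaternary, C8 is para), giving carbinol 36 as in the ortho-specific hydroxyalkylation of bromomagnesium phenoxides by aldehydes, the closest known reaction. BF3·OEt2 then ionises this benzylic carbinol, flanked by O5 and O7, to ortho-quinone methide 37, whose methide carbon is captured by an ortho carbon of the tethered 3,5-bis(benzyloxy)phenoxy ring; such Friedel–Crafts trapping of ortho-quinone methides by electron-rich arenes is known between two molecules but has not been used to close a flavan pyran ring. The pyran ring of B closes in a 6-exo-trig mode with respect to the methide C=C (the attacking arene π bond lies inside the new ring), and both ortho carbons of the symmetric ring give the same product. The new stereocentre C4 of unit B is set by the C2 and C3 centres of the tether: in the chair-like closure the C2 aryl is equatorial and the C3 benzyloxy axial, and the arene adds to the methide face that puts the unit A aryl pseudo-axial and anti to O3 (4β, 3,4-trans), the isomer that should also accumulate if the capture reverses under the Lewis acid. The step needs regioselectivity on unit A and chemoselectivity in the capture: the first is secured by the single free phenol, the second by the six-membered closure onto the phloroglucinol-type ring, which should outrun five-membered closure onto the catechol ring and attack by a second molecule.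

Step 27
Reactants: 38 benzylated bromo tetramer
Product: 39 epicatechin-(4β→6)-epiafzelechin-(4β→8)-epicatechin-(4β→6)-epicatechin (CNP0103636.1)
Conditions: H2 (1 atm), Pd(OH)2/C, Et3N (2 equiv), THF/MeOH/H2O, rt
Reagents that add atoms: none
Why: Catalytic hydrogenolysis cleaves the eighteen benzyl ethers and the aryl C–Br bond in one operation under neutral conditions that leave the interflavan bonds and all stereocentres untouched.

**Compound list**

1 | (S)-4-benzyl-3-[(benzyloxy)acetyl]-1,3-oxazolidin-2-one | O=C(COCc1ccccc1)N1[C@@H](Cc2ccccc2)COC1=O | starting material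
2 | 4-(benzyloxy)benzaldehyde | O=Cc1ccc(OCc2ccccc2)cc1 | starting material
3 | dibutylboron (Z)-enolate of 1 | CCCCB(CCCC)O/C(=C\OCc1ccccc1)N1[C@@H](Cc2ccccc2)COC1=O | intermediate
4 | (4S)-4-benzyl-3-[(2S,3R)-2-(benzyloxy)-3-[4-(benzyloxy)phenyl]-3-hydroxypropanoyl]-1,3-oxazolidin-2-one | O=C(N1[C@@H](Cc2ccccc2)COC1=O)[C@@H](OCc1ccccc1)[C@H](O)c1ccc(OCc2ccccc2)cc1 | intermediate
5 | (1R,2R)-2-(benzyloxy)-1-[4-(benzyloxy)phenyl]propane-1,3-diol | OC[C@@H](OCc1ccccc1)[C@H](O)c1ccc(OCc2ccccc2)cc1 | intermediate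
6 | (1R,2R)-2-(benzyloxy)-1-[4-(benzyloxy)phenyl]-3-[(triisopropylsilyl)oxy]propan-1-ol | CC(C)[Si](OC[C@@H](OCc1ccccc1)[C@H](O)c1ccc(OCc2ccccc2)cc1)(C(C)C)C(C)C | intermediate
7 | 1,3-bis(benzyloxy)-5-iodobenzene | Ic1cc(OCc2ccccc2)cc(OCc2ccccc2)c1 | starting material
8 | [(2R,3R)-2-(benzyloxy)-3-[3,5-bis(benzyloxy)phenoxy]-3-[4-(benzyloxy)phenyl]propoxy]tri(propan-2-yl)silane | CC(C)[Si](OC[C@@H](OCc1ccccc1)[C@H](Oc1cc(OCc2ccccc2)cc(OCc2ccccc2)c1)c1ccc(OCc2ccccc2)cc1)(C(C)C)C(C)C | intermediate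
9 | (2R,3R)-2-(benzyloxy)-3-[3,5-bis(benzyloxy)phenoxy]-3-[4-(benzyloxy)phenyl]propan-1-ol | OC[C@@H](OCc1ccccc1)[C@H](Oc1cc(OCc2ccccc2)cc(OCc2ccccc2)c1)c1ccc(OCc2ccccc2)cc1 | intermediate
10 | (2S,3R)-2-(benzyloxy)-3-[3,5-bis(benzyloxy)phenoxy]-3-[4-(benzyloxy)phenyl]propanal | O=C[C@@H](OCc1ccccc1)[C@H](Oc1cc(OCc2ccccc2)cc(OCc2ccccc2)c1)c1ccc(OCc2ccccc2)cc1 | intermediate
11 | (2S,3R)-2-(benzyloxy)-3-[3,5-bis(benzyloxy)phenoxy]-3-[4-(benzyloxy)phenyl]propanoic acid | OC(=O)[C@@H](OCc1ccccc1)[C@H](Oc1cc(OCc2ccccc2)cc(OCc2ccccc2)c1)c1ccc(OCc2ccccc2)cc1 | intermediate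
12 | mixed anhydride of 11 with trifluoroacetic acid | FC(F)(F)C(=O)OC(=O)[C@@H](OCc1ccccc1)[C@H](Oc1cc(OCc2ccccc2)cc(OCc2ccccc2)c1)c1ccc(OCc2ccccc2)cc1 | intermediate
13 | (2R,3S)-3,5,7-tris(benzyloxy)-2-[4-(benzyloxy)phenyl]-2,3-dihydro-4H-chromen-4-one (2,3-cis) | O=C1c2c(OCc9ccccc9)cc(OCc9ccccc9)cc2O[C@H](c2ccc(OCc9ccccc9)cc2)[C@@H]1OCc9ccccc9 | intermediate
14 | (2R,3S)-3,7-bis(benzyloxy)-2-[4-(benzyloxy)phenyl]-5-hydroxy-2,3-dihydro-4H-chromen-4-one | O=C1c2c(O)cc(OCc9ccccc9)cc2O[C@H](c2ccc(OCc9ccccc9)cc2)[C@@H]1OCc9ccccc9 | intermediate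
15 | (2R,3R)-3,7-bis(benzyloxy)-2-[4-(benzyloxy)phenyl]chromane-4,5-diol, C4 epimers | OC1c2c(O)cc(OCc9ccccc9)cc2O[C@H](c2ccc(OCc9ccccc9)cc2)[C@@H]1OCc9ccccc9 | intermediate
16 | (2R)-2,3-cis-3,7-bis(benzyloxy)-2-[4-(benzyloxy)phenyl]chromane-4,5-diyl diacetate, C4 epimers | CC(=O)OC1c2c(OC(C)=O)cc(OCc9ccccc9)cc2O[C@H](c2ccc(OCc9ccccc9)cc2)[C@@H]1OCc9ccccc9 | intermediate
17 | (−)-epicatechin | O[C@@H]1Cc2c(O)cc(O)cc2O[C@@H]1c1ccc(O)c(O)c1 | starting material
18 | 5,7,3′,4′-tetra-O-benzyl-(−)-epicatechin | O[C@@H]1Cc2c(OCc9ccccc9)cc(OCc9ccccc9)cc2O[C@@H]1c1ccc(OCc9ccccc9)c(OCc9ccccc9)c1 | intermediate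
19 | (2R,3R)-3,5,7-tris(benzyloxy)-2-[3,4-bis(benzyloxy)phenyl]chromane | C(c9ccccc9)O[C@@H]1Cc2c(OCc9ccccc9)cc(OCc9ccccc9)cc2O[C@@H]1c1ccc(OCc9ccccc9)c(OCc9ccccc9)c1 | intermediate
20 | (2R,3R,4S)-3,5,7-tris(benzyloxy)-2-[3,4-bis(benzyloxy)phenyl]-4-(2-ethoxyethoxy)chromane (4β) | c1c(OCc9ccccc9)cc(OCc9ccccc9)c2c1O[C@H](c1ccc(OCc9ccccc9)c(OCc9ccccc9)c1)[C@H](OCc9ccccc9)[C@H]2OCCOCC | intermediate
21 | (2R,3S,4S)-3,5,7-tris(benzyloxy)-2-[3,4-bis(benzyloxy)phenyl]-4-[(2,6-dimethylphenyl)sulfanyl]chromane (4β) | c1c(OCc9ccccc9)cc(OCc9ccccc9)c2c1O[C@H](c1ccc(OCc9ccccc9)c(OCc9ccccc9)c1)[C@H](OCc9ccccc9)[C@H]2Sc1c(C)cccc1C | intermediate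
22 | (2R,3R)-3,5,7-tris(benzyloxy)-2-[3,4-bis(benzyloxy)phenyl]-8-bromochromane | C(c9ccccc9)O[C@@H]1Cc2c(OCc9ccccc9)cc(OCc9ccccc9)c(Br)c2O[C@@H]1c1ccc(OCc9ccccc9)c(OCc9ccccc9)c1 | intermediate
23 | 5-O-acetyl-3,7,4′-tri-O-benzylepiafzelechin-(4β→8)-[3,5,7,3′,4′-penta-O-benzyl-4β-(2,6-dimethylphenylthio)epicatechin] | C(c9ccccc9)Oc1ccc(cc1)[C@H]2Oc3cc(OCc9ccccc9)cc(OC(C)=O)c3[C@H](c6c(OCc9ccccc9)cc(OCc9ccccc9)c7c6O[C@H](c8ccc(OCc9ccccc9)c(OCc9ccccc9)c8)[C@H](OCc9ccccc9)[C@H]7Sc8c(C)cccc8C)[C@H]2OCc9ccccc9 | intermediate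
24 | 5-O-acetyl-3,7,4′-tri-O-benzylepiafzelechin-(4β→8)-(penta-O-benzylepicatechin)-(4β→6)-(8-bromo-penta-O-benzylepicatechin) | C(c9ccccc9)Oc1ccc(cc1)[C@H]2Oc3cc(OCc9ccccc9)cc(OC(C)=O)c3[C@H](c6c(OCc9ccccc9)cc(OCc9ccccc9)c7c6O[C@H](c8ccc(OCc9ccccc9)c(OCc9ccccc9)c8)[C@H](OCc9ccccc9)[C@H]7c6c(OCc9ccccc9)c(Br)c7c(c6OCc9ccccc9)C[C@@H](OCc9ccccc9)[C@@H](c8ccc(OCc9ccccc9)c(OCc9ccccc9)c8)O7)[C@H]2OCc9ccccc9 | intermediate
25 | 3,7,4′-tri-O-benzylepiafzelechin-(4β→8)-(penta-O-benzylepicatechin)-(4β→6)-(8-bromo-penta-O-benzylepicatechin), 5-OH of unit A free | C(c9ccccc9)Oc1ccc(cc1)[C@H]2Oc3cc(OCc9ccccc9)cc(O)c3[C@H](c6c(OCc9ccccc9)cc(OCc9ccccc9)c7c6O[C@H](c8ccc(OCc9ccccc9)c(OCc9ccccc9)c8)[C@H](OCc9ccccc9)[C@H]7c6c(OCc9ccccc9)c(Br)c7c(c6OCc9ccccc9)C[C@@H](OCc9ccccc9)[C@@H](c8ccc(OCc9ccccc9)c(OCc9ccccc9)c8)O7)[C@H]2OCc9ccccc9 | intermediate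
26 | (4S)-3-[(benzyloxy)acetyl]-4-(propan-2-yl)-1,3-oxazolidin-2-one | O=C(COCc1ccccc1)N1[C@@H](C(C)C)COC1=O | starting material
27 | 3,4-bis(benzyloxy)benzaldehyde | O=Cc1ccc(OCc2ccccc2)c(OCc2ccccc2)c1 | starting material
28 | dibutylboron (Z)-enolate of 26 | CCCCB(CCCC)O/C(=C\OCc1ccccc1)N1[C@@H](C(C)C)COC1=O | intermediate
29 | (4S)-3-[(2S,3R)-2-(benzyloxy)-3-[3,4-bis(benzyloxy)phenyl]-3-hydroxypropanoyl]-4-(propan-2-yl)-1,3-oxazolidin-2-one | O=C(N1[C@@H](C(C)C)COC1=O)[C@@H](OCc1ccccc1)[C@H](O)c1ccc(OCc2ccccc2)c(OCc2ccccc2)c1 | intermediate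
30 | (1R,2R)-2-(benzyloxy)-1-[3,4-bis(benzyloxy)phenyl]propane-1,3-diol | OC[C@@H](OCc1ccccc1)[C@H](O)c1ccc(OCc2ccccc2)c(OCc2ccccc2)c1 | intermediate
31 | (1R,2R)-2-(benzyloxy)-1-[3,4-bis(benzyloxy)phenyl]-3-[(triisopropylsilyl)oxy]propan-1-ol | CC(C)[Si](OC[C@@H](OCc1ccccc1)[C@H](O)c1ccc(OCc2ccccc2)c(OCc2ccccc2)c1)(C(C)C)C(C)C | intermediate
32 | [(2R,3R)-2-(benzyloxy)-3-[3,4-bis(benzyloxy)phenyl]-3-[3,5-bis(benzyloxy)phenoxy]propoxy]tri(propan-2-yl)silane | CC(C)[Si](OC[C@@H](OCc1ccccc1)[C@H](Oc1cc(OCc2ccccc2)cc(OCc2ccccc2)c1)c1ccc(OCc2ccccc2)c(OCc2ccccc2)c1)(C(C)C)C(C)C | intermediate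
33 | (2R,3R)-2-(benzyloxy)-3-[3,4-bis(benzyloxy)phenyl]-3-[3,5-bis(benzyloxy)phenoxy]propan-1-ol | OC[C@@H](OCc1ccccc1)[C@H](Oc1cc(OCc2ccccc2)cc(OCc2ccccc2)c1)c1ccc(OCc2ccccc2)c(OCc2ccccc2)c1 | intermediate
34 | (2S,3R)-2-(benzyloxy)-3-[3,4-bis(benzyloxy)phenyl]-3-[3,5-bis(benzyloxy)phenoxy]propanal | O=C[C@@H](OCc1ccccc1)[C@H](Oc1cc(OCc2ccccc2)cc(OCc2ccccc2)c1)c1ccc(OCc2ccccc2)c(OCc2ccccc2)c1 | intermediate
35 | bromomagnesium 5-phenoxide of 25 | C(c9ccccc9)Oc1ccc(cc1)[C@H]2Oc3cc(OCc9ccccc9)cc(O[Mg]Br)c3[C@H](c6c(OCc9ccccc9)cc(OCc9ccccc9)c7c6O[C@H](c8ccc(OCc9ccccc9)c(OCc9ccccc9)c8)[C@H](OCc9ccccc9)[C@H]7c6c(OCc9ccccc9)c(Br)c7c(c6OCc9ccccc9)C[C@@H](OCc9ccccc9)[C@@H](c8ccc(OCc9ccccc9)c(OCc9ccccc9)c8)O7)[C@H]2OCc9ccccc9 | intermediate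
36 | C6(A) ortho-hydroxybenzyl alcohol adduct of 25 and 34 (held as its magnesium chelate; carbinol carbon unassigned) | C(c9ccccc9)Oc1ccc(cc1)[C@H]2Oc3cc(OCc9ccccc9)c(C(O)[C@@H](OCc9ccccc9)[C@H](Oc4cc(OCc9ccccc9)cc(OCc9ccccc9)c4)c4ccc(OCc9ccccc9)c(OCc9ccccc9)c4)c(O)c3[C@H](c6c(OCc9ccccc9)cc(OCc9ccccc9)c7c6O[C@H](c8ccc(OCc9ccccc9)c(OCc9ccccc9)c8)[C@H](OCc9ccccc9)[C@H]7c6c(OCc9ccccc9)c(Br)c7c(c6OCc9ccccc9)C[C@@H](OCc9ccccc9)[C@@H](c8ccc(OCc9ccccc9)c(OCc9ccccc9)c8)O7)[C@H]2OCc9ccccc9 | intermediate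
37 | ortho-quinone methide of unit A (C5=O, exocyclic C6=CH to the B tether; methide geometry open) | C(c9ccccc9)Oc1ccc(cc1)[C@H]2OC=3C=C(OCc9ccccc9)C(=C[C@@H](OCc9ccccc9)[C@H](Oc4cc(OCc9ccccc9)cc(OCc9ccccc9)c4)c4ccc(OCc9ccccc9)c(OCc9ccccc9)c4)C(=O)C=3[C@H](c6c(OCc9ccccc9)cc(OCc9ccccc9)c7c6O[C@H](c8ccc(OCc9ccccc9)c(OCc9ccccc9)c8)[C@H](OCc9ccccc9)[C@H]7c6c(OCc9ccccc9)c(Br)c7c(c6OCc9ccccc9)C[C@@H](OCc9ccccc9)[C@@H](c8ccc(OCc9ccccc9)c(OCc9ccccc9)c8)O7)[C@H]2OCc9ccccc9 | intermediate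
38 | (penta-O-benzylepicatechin)-(4β→6)-(3,7,4′-tri-O-benzylepiafzelechin)-(4β→8)-(penta-O-benzylepicatechin)-(4β→6)-(8-bromo-penta-O-benzylepicatechin), 5-OH of unit A free | C(c9ccccc9)Oc1ccc(cc1)[C@H]2Oc3cc(OCc9ccccc9)c([C@H]4c5c(OCc9ccccc9)cc(OCc9ccccc9)cc5O[C@H](c8ccc(OCc9ccccc9)c(OCc9ccccc9)c8)[C@@H]4OCc9ccccc9)c(O)c3[C@H](c6c(OCc9ccccc9)cc(OCc9ccccc9)c7c6O[C@H](c8ccc(OCc9ccccc9)c(OCc9ccccc9)c8)[C@H](OCc9ccccc9)[C@H]7c6c(OCc9ccccc9)c(Br)c7c(c6OCc9ccccc9)C[C@@H](OCc9ccccc9)[C@@H](c8ccc(OCc9ccccc9)c(OCc9ccccc9)c8)O7)[C@H]2OCc9ccccc9 | intermediate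
39 | epicatechin-(4β→6)-epiafzelechin-(4β→8)-epicatechin-(4β→6)-epicatechin (CNP0103636.1) | Oc1ccc([C@H]2Oc3cc(O)c([C@H]4c5c(O)cc(O)cc5O[C@H](c5ccc(O)c(O)c5)[C@@H]4O)c(O)c3[C@H](c3c(O)cc(O)c4c3O[C@H](c3ccc(O)c(O)c3)[C@H](O)[C@H]4c3c(O)cc4c(c3O)C[C@@H](O)[C@@H](c3ccc(O)c(O)c3)O4)[C@H]2O)cc1 | target

**Count**

Total step count: 27. Longest linear sequence: 16 steps (steps 1–11, 17, 18, 19, 26, 27).

**Steps most likely to fail**

Step 26. Proton transfer from the α-carbon of the aldehyde to the phenoxide (epimerisation, β-elimination of the aryloxide) may outpace C–C bond formation at the hindered C6. After ionisation, attack by a second molecule or loss of facial control in the ring closure may compete. The fallback uses the established halogen-capping logic for 4→6 bonds and sets out from 25. The free 5-hydroxyl is benzylated (BnBr, K2CO3, DMF) to the fully benzylated bromo trimer F1. NBS at low temperature then brominates C8 of unit A, the most accessible activated position, to give the dibromo trimer F2, in which C6 of unit A is the best remaining nucleophilic carbon. In parallel, 22 is oxidised with DDQ and 2-ethoxyethanol to the C8-capped electrophile F3. TMSOTf-promoted Friedel–Crafts coupling of F3 with F2 (CH2Cl2, −78 °C) should give the tribrominated, fully benzylated tetramer F4 with the usual 4β selectivity. Hydrogenolysis over Pd(OH)2/C with Et3N removes the benzyl groups and the three bromines and comes back to the route at 39.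

Step 18. Ionisation of the aryl thioether by silver may be slow or incomplete, and acid released during the coupling may cleave and scramble the A–C bond before the hindered, bromine-deactivated C6 of 22 captures the cation. The fallback installs an oxygen leaving group late instead and sets out from 16 and 19. BF3·OEt2 coupling of 16 with 19 (C8 of 19 as nucleophile) gives the dimer F5, which has no leaving group on unit C. DDQ with 2-ethoxyethanol then oxidises its only benzylic methylene, C4 of unit C, to the 4β-ether dimer F6. TMSOTf-promoted coupling of F6 with 22 comes back to the route at 24.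

Step 4 (and its twin, step 23). Ligand exchange of the hindered benzylic alkoxide at copper may be too slow at a temperature the substrate tolerates, so that oxidation of the benzylic alcohol or migration of the silyl group takes over. The fallback forms the same O–aryl bond without a metal and sets out from 7. Oxidation with mCPBA and TsOH followed by capture with 1,3,5-trimethoxybenzene gives the diaryliodonium tosylate F7. The sodium alkoxide of 6 (NaH, toluene, rt) is then arylated by F7 through ligand coupling at trivalent iodine, the trimethoxyphenyl group staying on iodine, and the route is rejoined at 8. The same salt arylates 31 to give 32.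

**Further compounds**

F1 | step 26 | 3,5,7,4′-tetra-O-benzylepiafzelechin-(4β→8)-(penta-O-benzylepicatechin)-(4β→6)-(8-bromo-penta-O-benzylepicatechin) | C(c9ccccc9)Oc1ccc(cc1)[C@H]2Oc3cc(OCc9ccccc9)cc(OCc9ccccc9)c3[C@H](c6c(OCc9ccccc9)cc(OCc9ccccc9)c7c6O[C@H](c8ccc(OCc9ccccc9)c(OCc9ccccc9)c8)[C@H](OCc9ccccc9)[C@H]7c6c(OCc9ccccc9)c(Br)c7c(c6OCc9ccccc9)C[C@@H](OCc9ccccc9)[C@@H](c8ccc(OCc9ccccc9)c(OCc9ccccc9)c8)O7)[C@H]2OCc9ccccc9
F2 | step 26 | F1 with bromine at C8 of unit A | C(c9ccccc9)Oc1ccc(cc1)[C@H]2Oc3c(Br)c(OCc9ccccc9)cc(OCc9ccccc9)c3[C@H](c6c(OCc9ccccc9)cc(OCc9ccccc9)c7c6O[C@H](c8ccc(OCc9ccccc9)c(OCc9ccccc9)c8)[C@H](OCc9ccccc9)[C@H]7c6c(OCc9ccccc9)c(Br)c7c(c6OCc9ccccc9)C[C@@H](OCc9ccccc9)[C@@H](c8ccc(OCc9ccccc9)c(OCc9ccccc9)c8)O7)[C@H]2OCc9ccccc9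
F3 | step 26 | (2R,3R,4S)-3,5,7-tris(benzyloxy)-2-[3,4-bis(benzyloxy)phenyl]-8-bromo-4-(2-ethoxyethoxy)chromane (4β) | Brc1c(OCc9ccccc9)cc(OCc9ccccc9)c2c1O[C@H](c1ccc(OCc9ccccc9)c(OCc9ccccc9)c1)[C@H](OCc9ccccc9)[C@H]2OCCOCC
F4 | step 26 | (8-bromo-penta-O-benzylepicatechin)-(4β→6)-(8-bromo-3,5,7,4′-tetra-O-benzylepiafzelechin)-(4β→8)-(penta-O-benzylepicatechin)-(4β→6)-(8-bromo-penta-O-benzylepicatechin) | C(c9ccccc9)Oc1ccc(cc1)[C@H]2Oc3c(Br)c(OCc9ccccc9)c([C@H]4c5c(OCc9ccccc9)cc(OCc9ccccc9)c(Br)c5O[C@H](c8ccc(OCc9ccccc9)c(OCc9ccccc9)c8)[C@@H]4OCc9ccccc9)c(OCc9ccccc9)c3[C@H](c6c(OCc9ccccc9)cc(OCc9ccccc9)c7c6O[C@H](c8ccc(OCc9ccccc9)c(OCc9ccccc9)c8)[C@H](OCc9ccccc9)[C@H]7c6c(OCc9ccccc9)c(Br)c7c(c6OCc9ccccc9)C[C@@H](OCc9ccccc9)[C@@H](c8ccc(OCc9ccccc9)c(OCc9ccccc9)c8)O7)[C@H]2OCc9ccccc9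
F5 | step 18 | 5-O-acetyl-3,7,4′-tri-O-benzylepiafzelechin-(4β→8)-(3,5,7,3′,4′-penta-O-benzylepicatechin) | C(c9ccccc9)Oc1ccc(cc1)[C@H]2Oc3cc(OCc9ccccc9)cc(OC(C)=O)c3[C@H](c6c(OCc9ccccc9)cc(OCc9ccccc9)c7c6O[C@H](c8ccc(OCc9ccccc9)c(OCc9ccccc9)c8)[C@H](OCc9ccccc9)C7)[C@H]2OCc9ccccc9
F6 | step 18 | F5 with a 4β-(2-ethoxyethoxy) group on C4 of unit C | C(c9ccccc9)Oc1ccc(cc1)[C@H]2Oc3cc(OCc9ccccc9)cc(OC(C)=O)c3[C@H](c6c(OCc9ccccc9)cc(OCc9ccccc9)c7c6O[C@H](c8ccc(OCc9ccccc9)c(OCc9ccccc9)c8)[C@H](OCc9ccccc9)[C@H]7OCCOCC)[C@H]2OCc9ccccc9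
F7 | step 4 | [3,5-bis(benzyloxy)phenyl](2,4,6-trimethoxyphenyl)iodonium 4-methylbenzenesulfonate | COc1cc(OC)c([I+]c2cc(OCc3ccccc3)cc(OCc3ccccc3)c2)c(OC)c1.Cc1ccc(cc1)S(=O)(=O)[O-]
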